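Readings and results were computed with constants of no real substance, noise included.

Leftover incoming ligand was the first thing I asked about in these flasks, where a starting complex exchanged its ligands for incoming ligand step by step.

all flasks: starting complex 12 mM
- epsilon: incoming ligand 13 mM; run made earlier
- eta: incoming ligand 62 mM; run made earlier
- Tuesday's: incoming ligand 12.0 mM; time 2.0 h
- Sunday's: incoming ligand 30.0 mM; time 2.0 h
- Friday's: incoming ligand 48.0 mM; time 2.0 h

- epsilon (time / min: complex with three exchanged / %, complex with two exchanged / %): 5.00: 0.6, 1.1; 12.0: 0, 1.6; 25.0: 1.0, 5.4; 60.0: 0.9, 6.6
- eta (time / min: complex with three exchanged / %, complex with two exchanged / %): 15.0: 2.4, 25.2; 30.0: 7.9, 37.8; 50.0: 17.2, 39.0; 60.0: 20.0, 38.9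

(scatter of a reading: 1 percentage point)

- amount of complex with three exchanged at the end, in percent of the starting complex charged, for each flask in turn (Tuesday's, Sunday's, Friday's)



In the eta run, from 30.0 min to 60.0 min, complex with three exchanged gained 12 percentage points in 30.0 min while complex with two exchanged averaged 38.4%. As a reading from values good to 1 point each, that made a pseudo-first-order constant of 0.0105 /min. Counting as taken up the ligand held in those two measured complexes and in no other form, I estimated leftover [incoming ligand] at 47.8 mM. I therefore defined the third-step constant, the gain per minute over [complex with two exchanged] times leftover [incoming ligand], and read it as 2.20 × 10⁻⁴ /mM/min.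

Then I turned the settings. By hand, a larger ligand charge should raise both factors of that rate. The readings at 60.0 min agreed roughly: complex with two exchanged in the epsilon run stood at 0.170 of its eta value, for a charge ratio of 0.210. So I let the rate go with the square of the charge. By hand, a longer time should add product in a straight line while [complex with two exchanged] holds, and in the eta run it read 37.8%, then 38.9%. Running the eta gain on to 2.0 h and scaling by the square of the charge, I reckoned for Tuesday's, Sunday's and Friday's flasks 1.66%, 10.3% and 26.5%.

The forecast gave 1.2%, 10% and 25%, with the remark “I shade these down slightly, since the last eta interval hints at slowing”.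

Tuesday's, Sunday's and Friday's flasks gave 0.374%, 9.65% and 26.1%.

    starting complex + incoming ligand ⇌ leaving ligand + complex with one exchanged (K = 16.0, k = 0.0920 /M/s)
    complex with one exchanged + incoming ligand ⇌ leaving ligand + complex with two exchanged (K = 0.360, k = 0.0110 /M/s)
    complex with two exchanged + incoming ligand ⇌ leaving ligand + complex with three exchanged (K = 0.890, k = 0.00470 /M/s)
    leaving ligand → by-product carried off (k = 2.40 × 10⁻⁴ /s)

In Sunday's flask, complex with two exchanged stood at 32.0% at the end, with 40.2% of the incoming ligand left. From 1.00 h to 2.00 h, the third-step constant with the mean simulated amounts gives a gain of 5 points, and the flask gained 5.7 points. Over the same span in Friday's flask, the constant gives 13 points, and the flask gained 14 points.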